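## Retrosynthetic overview

(Germacrane numbering: ring C1–C10, lactone carbons C11–C13, C14 on C10, C15 on C4.)

1. Target 21 ⇐ bis-silyl ether 20 ⇐ acyclic iodide/bromoalkene 19: the C9–C10 bond is closed last by a nickel-mediated radical macrocyclization (primary C9 radical captured at the C10 alkenyl–nickel).
2. 19 ⇐ diol 15 (primary iodide, angelate on O8) ⇐ 13: the C1/C3 anti-diol comes from a boron aldol of methyl ketone 8 with 2-bromoacrolein, then a hydroxyl-directed reduction.
3. Lactone 8 (C6/C7 cis, C8 from the chiral pool) ⇐ Z-keto-enal 2 + allylic bromide 6 by indium Barbier allylation and lactonization.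
4. 2 ⇐ 2,3-dimethylfuran (Z-olefin inherited from the ring); 6 ⇐ (S)-but-3-ene-1,2-diol + methyl 2-(bromomethyl)acrylate by cross-metathesis.
5. Ring order: γ-lactone first (step 4), ten-membered carbocycle last (step 11).

Assumption: 2-bromoprop-2-enal (9) is bought as such and distilled immediately before use.

## Route

Step 1
Reactants: 1 2,3-dimethylfuran
Product: 2 (2Z)-3-methyl-4-oxopent-2-enal
Conditions: dimethyldioxirane (1.05 equiv), acetone, −78 → −20 °C; concentrated cold, used at once
Reagents that add atoms: dimethyldioxirane (CC1(C)OO1)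
Why: Oxidative furan ring opening (epoxidation of the 2,3-bond and collapse of the epoxide) gives the cis-enedione, so the Z geometry of the later C4=C5 olefin is inherited from the ring; no stereocentre is formed.

Step 2
Reactants: 3 (2S)-but-3-ene-1,2-diol
Product: 4 (4S)-4-ethenyl-2,2-dimethyl-1,3-dioxolane
Conditions: Me2C(OMe)2, PPTS (cat.), CH2Cl2, rt
Reagents that add atoms: 2,2-dimethoxypropane (COC(C)(C)OC)
Why: Acetonide formation by transacetalization; the stereocentre (later C8) comes from the chiral pool and is not touched.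

Step 3
Reactants: 4 (4S)-4-ethenyl-2,2-dimethyl-1,3-dioxolane; 5 methyl 2-(bromomethyl)prop-2-enoate
Product: 6 methyl (2Z)-2-(bromomethyl)-3-[(4S)-2,2-dimethyl-1,3-dioxolan-4-yl]prop-2-enoate
Conditions: 5 (3 equiv), second-generation Hoveyda–Grubbs catalyst RuCl2(H2IMes)(=CH-C6H4-2-OiPr) (5 mol %), CH2Cl2, 40 °C
Reagents that add atoms: none
Why: Olefin cross-metathesis gives the more stable trisubstituted enoate with the dioxolane trans to the ester (cis to CH2Br, hence Z); C8 is unaffected.

Step 4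
Reactants: 2 (2Z)-3-methyl-4-oxopent-2-enal; 6 allylic bromide
Product: 8 cis-lactone (4S,5S)-4-[(4S)-dioxolanyl]-3-methylidene-5-[(1Z)-2-methyl-3-oxobutenyl]oxolan-2-one, via hydroxy ester 7 (not isolated)
Conditions: In powder, THF/H2O (1:1), 0 °C → rt; extractive work-up; NaH (0.1 equiv), THF, 0 °C
Reagents that add atoms: none
Why: Indium-mediated Barbier allylation is aldehyde-selective and passes through a closed chair transition state with the substituent cis to the CH2–In carbon axial, so C6 and C7 come out cis on the lactone (syn adduct); with the C8–H eclipsing the olefin (allylic 1,3-strain) the aldehyde and indium engage the face flanked by the small dioxolane oxygen rather than by C9, placing C11 anti to O8 as in the target, and catalytic alkoxide then closes the γ-lactone on O6 before the cis-γ-hydroxy enone can dehydrate to a furan.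

Step 5
Reactants: 8 lactone methyl ketone; 9 2-bromoprop-2-enal
Product: 12 β-hydroxy enone (C1 carbinol S), via boron enolate 10 (not isolated), via boron aldolate 11 (not isolated)
Conditions: (+)-Ipc2BCl, Et3N, Et2O, 0 °C; 9, −78 → −20 °C; H2O2, pH 7 buffer, MeOH, 0 °C
Reagents that add atoms: none
Why: Paterson boron aldol of a methyl ketone: the kinetic cross-conjugated bis(isopinocampheyl)boron enolate adds to the aldehyde under reagent control (si-face attack expected for this antipode; the other antipode is used if Mosher analysis shows the reverse) and sets C1 as S, the remote lactone stereocentres having no influence.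

Step 6
Reactants: 12 β-hydroxy enone
Product: 13 anti-1,3-diol (C1 S, C3 S)
Conditions: Me4NBH(OAc)3, MeCN/AcOH (1:1), −35 °C
Reagents that add atoms: none
Why: Evans–Saksena reduction: the C1 hydroxyl binds the triacetoxyborohydride and delivers hydride intramolecularly through a chair transition state, giving the 1,3-anti diol and setting C3 as S.

Step 7
Reactants: 13 anti-1,3-diol
Product: 14 bis(tert-butyldimethylsilyl) ether
Conditions: TBSOTf (2.6 equiv), 2,6-lutidine, CH2Cl2, −78 °C
Reagents that add atoms: tert-butyldimethylsilyl trifluoromethanesulfonate (CC(C)(C)[Si](C)(C)OS(=O)(=O)C(F)(F)F)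
Why: Silyl ether formation; the low temperature and hindered base leave the acetonide and the α-methylene lactone untouched, and no stereocentre is affected.

Step 8
Reactants: 14 bis-silyl ether acetonide
Product: 15 lactone 1,2-diol (C8 and C9 hydroxyls free)
Conditions: PPTS, MeOH, rt
Reagents that add atoms: none
Why: Acid-catalysed transacetalization (methanolysis) of the terminal acetonide, which is far more labile than the secondary allylic silyl ethers; C8 is unchanged.

Step 9
Reactants: 15 lactone 1,2-diol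
Product: 16 primary iodide with free C8 hydroxyl
Conditions: I2, PPh3, imidazole (premixed), CH2Cl2, 0 °C
Reagents that add atoms: iodine (II)
Why: Garegg–Samuelsson (Appel-type) iodination, selective for the primary hydroxyl on steric grounds; the C8 carbinol is not touched.

Step 10
Reactants: 16 iodo alcohol; 17 (2Z)-2-methylbut-2-enoic acid (angelic acid)
Product: 19 C8 angelate with C9 iodide and C10 bromoalkene, via mixed anhydride 18 (not isolated)
Conditions: 17, 2,4,6-Cl3C6H2COCl, Et3N, toluene, rt; then 16, DMAP, rt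
Reagents that add atoms: none
Why: Yamaguchi esterification acylates at oxygen with retention at C8, and the mixed-anhydride conditions at room temperature keep the Z (angelate) geometry.

Step 11
Reactants: 19 iodide/bromoalkene
Product: 20 ten-membered bis-silyl ether (1S,3S,6S,7R,8R)
Conditions: NiBr2·dme (30 mol %), 4,4′-di-tert-butyl-2,2′-bipyridine (30 mol %), Mn powder (4 equiv), NaI (0.5 equiv), DMA, 40 °C; 19 added over 12 h (final 2 mM)
Reagents that add atoms: none
Why: Proposed new method: nickel-catalysed reductive cross-electrophile macrocyclization, in which zerovalent nickel inserts into the alkenyl C10–Br bond, a monovalent nickel halide abstracts iodine from C9 to give a primary alkyl radical, and this radical is captured at the alkenyl–nickel centre of the same molecule before reductive elimination forms C9–C10; no stereocentre is created, the β-acyloxy radical does not eliminate, and slow addition suppresses oligomers; the closest known reaction type is the intermolecular nickel/bipyridine reductive coupling of alkenyl bromides with primary alkyl iodides.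

Step 12
Reactants: 20 macrocyclic bis-silyl ether
Product: 21 target
Conditions: HF·pyridine, pyridine, THF, 0 °C → rt
Reagents that add atoms: none
Why: Fluoride-mediated desilylation under buffered conditions that tolerate the angelate, the α-methylene lactone and the two allylic alcohols; no stereocentre is affected.

## Compound list

1 | 2,3-dimethylfuran | Cc1occc1C | starting material
2 | (2Z)-3-methyl-4-oxopent-2-enal | CC(=O)/C(C)=C\C=O | intermediate
3 | (2S)-but-3-ene-1,2-diol | C=C[C@H](O)CO | starting material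
4 | (4S)-4-ethenyl-2,2-dimethyl-1,3-dioxolane | C=C[C@H]1COC(C)(C)O1 | intermediate
5 | methyl 2-(bromomethyl)prop-2-enoate | C=C(CBr)C(=O)OC | starting material
6 | methyl (2Z)-2-(bromomethyl)-3-[(4S)-2,2-dimethyl-1,3-dioxolan-4-yl]prop-2-enoate | COC(=O)/C(CBr)=C/[C@H]1COC(C)(C)O1 | intermediate
7 | methyl (3S,4S,5Z)-3-[(4S)-2,2-dimethyl-1,3-dioxolan-4-yl]-4-hydroxy-6-methyl-2-methylidene-7-oxooct-5-enoate | COC(=O)C(=C)[C@@H]([C@@H](O)/C=C(/C)C(C)=O)[C@H]1COC(C)(C)O1 | intermediate
8 | (4S,5S)-4-[(4S)-2,2-dimethyl-1,3-dioxolan-4-yl]-3-methylidene-5-[(1Z)-2-methyl-3-oxobut-1-en-1-yl]oxolan-2-one | C=C1C(=O)O[C@@H](/C=C(/C)C(C)=O)[C@H]1[C@H]2COC(C)(C)O2 | intermediate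
9 | 2-bromoprop-2-enal | C=C(Br)C=O | starting material
10 | bis(isopinocampheyl)boron enolate of 8 (boron on the ketone oxygen, C2=C3 enol double bond) | C=C1C(=O)O[C@@H](/C=C(/C)C(=C)OB([C@H]3C[C@H]4C[C@@H]([C@@H]3C)C4(C)C)[C@H]3C[C@H]4C[C@@H]([C@@H]3C)C4(C)C)[C@H]1[C@H]2COC(C)(C)O2 | intermediate
11 | bis(isopinocampheyl)borinate ester of aldol 12 (boron on the C1 oxygen) | C=C1C(=O)O[C@@H](/C=C(/C)C(=O)C[C@H](OB([C@H]3C[C@H]4C[C@@H]([C@@H]3C)C4(C)C)[C@H]3C[C@H]4C[C@@H]([C@@H]3C)C4(C)C)C(Br)=C)[C@H]1[C@H]2COC(C)(C)O2 | intermediate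
12 | (4S,5S)-5-[(1Z,5S)-6-bromo-5-hydroxy-2-methyl-3-oxohepta-1,6-dien-1-yl]-4-[(4S)-2,2-dimethyl-1,3-dioxolan-4-yl]-3-methylideneoxolan-2-one | C=C1C(=O)O[C@@H](/C=C(/C)C(=O)C[C@H](O)C(Br)=C)[C@H]1[C@H]2COC(C)(C)O2 | intermediate
13 | (4S,5S)-5-[(1Z,3S,5S)-6-bromo-3,5-dihydroxy-2-methylhepta-1,6-dien-1-yl]-4-[(4S)-2,2-dimethyl-1,3-dioxolan-4-yl]-3-methylideneoxolan-2-one | C=C1C(=O)O[C@@H](/C=C(/C)[C@@H](O)C[C@H](O)C(Br)=C)[C@H]1[C@H]2COC(C)(C)O2 | intermediate
14 | (4S,5S)-5-[(1Z,3S,5S)-6-bromo-3,5-bis{[tert-butyl(dimethyl)silyl]oxy}-2-methylhepta-1,6-dien-1-yl]-4-[(4S)-2,2-dimethyl-1,3-dioxolan-4-yl]-3-methylideneoxolan-2-one | C=C1C(=O)O[C@@H](/C=C(/C)[C@@H](O[Si](C)(C)C(C)(C)C)C[C@H](O[Si](C)(C)C(C)(C)C)C(Br)=C)[C@H]1[C@H]2COC(C)(C)O2 | intermediate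
15 | (4R,5S)-5-[(1Z,3S,5S)-6-bromo-3,5-bis{[tert-butyl(dimethyl)silyl]oxy}-2-methylhepta-1,6-dien-1-yl]-4-[(1S)-1,2-dihydroxyethyl]-3-methylideneoxolan-2-one | C=C1C(=O)O[C@@H](/C=C(/C)[C@@H](O[Si](C)(C)C(C)(C)C)C[C@H](O[Si](C)(C)C(C)(C)C)C(Br)=C)[C@H]1[C@H](O)CO | intermediate
16 | (4R,5S)-5-[(1Z,3S,5S)-6-bromo-3,5-bis{[tert-butyl(dimethyl)silyl]oxy}-2-methylhepta-1,6-dien-1-yl]-4-[(1S)-1-hydroxy-2-iodoethyl]-3-methylideneoxolan-2-one | C=C1C(=O)O[C@@H](/C=C(/C)[C@@H](O[Si](C)(C)C(C)(C)C)C[C@H](O[Si](C)(C)C(C)(C)C)C(Br)=C)[C@H]1[C@H](O)CI | intermediate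
17 | (2Z)-2-methylbut-2-enoic acid (angelic acid) | C/C=C(/C)C(=O)O | starting material
18 | (2Z)-2-methylbut-2-enoic 2,4,6-trichlorobenzoic anhydride | C/C=C(/C)C(=O)OC(=O)c1c(Cl)cc(Cl)cc1Cl | intermediate
19 | (4S,5S)-5-[(1Z,3S,5S)-6-bromo-3,5-bis{[tert-butyl(dimethyl)silyl]oxy}-2-methylhepta-1,6-dien-1-yl]-4-[(1S)-2-iodo-1-{[(2Z)-2-methylbut-2-enoyl]oxy}ethyl]-3-methylideneoxolan-2-one | C=C1C(=O)O[C@@H](/C=C(/C)[C@@H](O[Si](C)(C)C(C)(C)C)C[C@H](O[Si](C)(C)C(C)(C)C)C(Br)=C)[C@H]1[C@H](OC(=O)/C(C)=C\C)CI | intermediate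
20 | (1S,3S,6S,7R,8R)-8-angeloyloxy-1,3-bis{[tert-butyl(dimethyl)silyl]oxy}germacra-4Z,10(14),11(13)-trien-12,6-olide | C=C1C(=O)O[C@H]2/C=C(/C)[C@@H](O[Si](C)(C)C(C)(C)C)C[C@H](O[Si](C)(C)C(C)(C)C)C(=C)C[C@@H](OC(=O)/C(C)=C\C)[C@@H]12 | intermediate
21 | (1S,3S,6S,7R,8R)-8-angeloyloxy-1,3-dihydroxygermacra-4Z,10(14),11(13)-trien-12,6-olide | C=C1C(=O)O[C@H]2/C=C(/C)[C@@H](O)C[C@H](O)C(=C)C[C@@H](OC(=O)/C(C)=C\C)[C@@H]12 | target

## Step count and risk

Total step count: 12. Longest linear sequence: 11 steps (3 → 4 → 6 → 8 → 12 → 13 → 14 → 15 → 16 → 19 → 20 → 21).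

**Step 11 (nickel radical macrocyclization).** The ten-membered ring is strained, the catalyst must work at high dilution, low-valent nickel may ionise the allylic lactone C6–O bond, and the β-acyloxy iodide may be reduced or eliminated. The fallback replaces radical capture with a two-electron cross-coupling and carries O8 as a silyl ether. It sets out from 16 and returns at 20. Compound 16 is silylated on O8 (TESOTf, 2,6-lutidine, CH2Cl2, −78 °C) to give the triethylsilyl ether F1. Zinc insertion (Zn dust, LiCl, THF, 30 °C) gives the alkylzinc iodide F2. Intramolecular Negishi coupling (Pd(OAc)2, CPhos, THF, slow addition) closes the ring to the O8-triethylsilyl macrocycle F3. HF·pyridine/pyridine at 0 °C removes only the triethylsilyl group to give the macrocyclic C8 alcohol F4. Yamaguchi esterification with 17 then gives 20.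

**Step 4 (Barbier allylation and lactonization on the Z-keto-enal).** The cis-enedione is labile, the intermediate cis-γ-hydroxy enone can close to a hemiketal and aromatise to a furan, and the facial sense relative to C8 rests on a model. The fallback is an allylboration, in which no free γ-hydroxy enone is liberated. It sets out from 6 and returns at 8. Allylic borylation of 6 (B2pin2, Pd2(dba)3, DMSO, rt) gives the allylboronate F5. Thermal allylboration of 2 (toluene, 50 °C, closed chair transition state, aldehyde-selective) gives a boron alkoxide that lactonises directly to 8.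

**Step 3 (cross-metathesis).** A 1,1-disubstituted acrylate carrying an allylic bromide is a poor metathesis partner for an allylic-oxygenated olefin. The fallback builds the same bromide by Morita–Baylis–Hillman chemistry. It sets out from 4 and returns at 6. Ozonolysis of 4 (O3, CH2Cl2, −78 °C; PPh3) gives (4R)-2,2-dimethyl-1,3-dioxolane-4-carbaldehyde F6. Reaction with methyl acrylate and DABCO gives the allylic alcohol F7 (both carbinol epimers, of no consequence). NBS/Me2S in CH2Cl2 effects the SN2′ bromination to 6.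

## Further compounds

F1 | step 11 | (4S,5S)-5-[(1Z,3S,5S)-6-bromo-3,5-bis{[tert-butyl(dimethyl)silyl]oxy}-2-methylhepta-1,6-dien-1-yl]-4-[(1S)-2-iodo-1-[(triethylsilyl)oxy]ethyl]-3-methylideneoxolan-2-one | C=C1C(=O)O[C@@H](/C=C(/C)[C@@H](O[Si](C)(C)C(C)(C)C)C[C@H](O[Si](C)(C)C(C)(C)C)C(Br)=C)[C@H]1[C@H](O[Si](CC)(CC)CC)CI
F2 | step 11 | alkylzinc iodide from F1 (C9–ZnI in place of C9–I, otherwise unchanged) | C=C1C(=O)O[C@@H](/C=C(/C)[C@@H](O[Si](C)(C)C(C)(C)C)C[C@H](O[Si](C)(C)C(C)(C)C)C(Br)=C)[C@H]1[C@H](O[Si](CC)(CC)CC)C[Zn]I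
F3 | step 11 | macrocycle 20 with a triethylsilyl ether on O8 in place of the angelate (same configuration at C1, C3, C6, C7, C8) | C=C1C(=O)O[C@H]2/C=C(/C)[C@@H](O[Si](C)(C)C(C)(C)C)C[C@H](O[Si](C)(C)C(C)(C)C)C(=C)C[C@@H](O[Si](CC)(CC)CC)[C@@H]12
F4 | step 11 | macrocycle 20 with a free C8 hydroxyl in place of the angelate (same configuration at C1, C3, C6, C7, C8) | C=C1C(=O)O[C@H]2/C=C(/C)[C@@H](O[Si](C)(C)C(C)(C)C)C[C@H](O[Si](C)(C)C(C)(C)C)C(=C)C[C@@H](O)[C@@H]12
F5 | step 4 | methyl (2E)-3-[(4S)-2,2-dimethyl-1,3-dioxolan-4-yl]-2-[(4,4,5,5-tetramethyl-1,3,2-dioxaborolan-2-yl)methyl]prop-2-enoate | COC(=O)/C(CB1OC(C)(C)C(C)(C)O1)=C/[C@H]2COC(C)(C)O2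
F6 | step 3 | (4R)-2,2-dimethyl-1,3-dioxolane-4-carbaldehyde | O=C[C@H]1COC(C)(C)O1
F7 | step 3 | methyl 2-{[(4R)-2,2-dimethyl-1,3-dioxolan-4-yl](hydroxy)methyl}prop-2-enoate (both carbinol epimers) | C=C(C(=O)OC)C(O)[C@H]1COC(C)(C)O1
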